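**Retrosynthetic overview**
1. The CH2 bridge is cut last. This gives enone methide 11 (from ring-A unit 4 plus one C1 iminium) and arene 9, mirroring the methionine-derived methylene coupling of fern phloroglucinols.
2. Ring A comes from a C6→C1 Claisen cyclisation of the gem-dimethyl tetraketide ester 3. Ester 3 is assembled in the same flask from acetylacetone dianion (1) and dimethyl dimethylmalonate (2).
3. Ring B comes from a C6→C1 Claisen cyclisation of the O-methyl tetraketide 8. Ester 8 is released from pyranone 7, which is triacetic-lactone methyl ether (5) plus a butanoyl unit (6).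
4. Rings A (step 1) and B (step 2) are built independently and joined in step 3.

Assumption: the target SMILES has no stereocentre, stereogenic double bond or axis, so the compound is achiral and no stereocontrol is needed. Enolised β-triketones are written in the tautomer used in the target SMILES.

**Step 1**
Reactants: 1 acetylacetone (pentane-2,4-dione); 2 dimethyl 2,2-dimethylmalonate
Product: 4 acetylfilicinic acid (2-acetyl-3,5-dihydroxy-4,4-dimethylcyclohexa-2,5-dien-1-one), via methyl 2,2-dimethyl-3,5,7-trioxooctanoate 3 (not isolated)
Conditions: commercial LDA (3.2 equiv), THF, −78 → 0 °C; 2 (1.0 equiv), 0 °C → rt, then 65 °C, 6 h; 2 M HCl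
Reagents that add atoms: none
Why: Proposed new method: the terminal carbanion of dilithio-acetylacetone acylates one ester of the non-enolisable diester 2 and the spare LDA turns 3 into its 4,6-dianion, and because C2 is quaternary the aldol (orsellinate) mode is blocked and the remaining ester cannot be deactivated by enolisation, so C6 attacks C1 in the same Claisen mode used by phloroglucinol-forming polyketide synthases, with any O-acylated enol lactone reopened by LiOMe and drained to the doubly stabilised dianion of 4; the closest known reaction types are Hauser–Harris acylation of β-diketone dianions with non-enolisable esters, the Dieckmann closure used for syncarpic acid, and the barbiturate-type double condensation of dialkylmalonates; no stereocentre is formed.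

**Step 2**
Reactants: 5 4-methoxy-6-methyl-2H-pyran-2-one; 6 N-methoxy-N-methylbutanamide
Product: 9 1-(2,6-dihydroxy-4-methoxyphenyl)butan-1-one, via 4-methoxy-6-(2-oxopentyl)-2H-pyran-2-one 7 (not isolated), via methyl (2E)-3-methoxy-5,7-dioxodec-2-enoate 8 (not isolated)
Conditions: commercial LDA (1.1 equiv), THF, −78 °C, 45 min; 6 (1.1 equiv), −78 → 0 °C; then Mg(OMe)2 (4 equiv, in MeOH), THF distilled out, reflux, 8 h; 1 M HCl
Reagents that add atoms: none
Why: The vinylogous C6-CH2 anion of 5 is acylated once by the Weinreb amide (Weinreb ketone synthesis, whose chelated adduct prevents proton transfer and over-addition), and Mg(OMe)2 then opens the pyranone at C2 to the (E)-enol-ether ester 8, whose ester and chain are held cis and whose Mg-chelated 5,7-diketonate attacks C1 through C6 (biomimetic Claisen/Dieckmann cyclisation, the pyranone-to-phloroglucinol rearrangement), with the enol ether suppressing the aldol mode and ending up as the 4-OMe group; no stereocentre is formed.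

**Step 3**
Reactants: 4 acetylfilicinic acid; 9 1-(2,6-dihydroxy-4-methoxyphenyl)butan-1-one
Product: 12 2-acetyl-6-[(3-butanoyl-2,4-dihydroxy-6-methoxyphenyl)methyl]-3,5-dihydroxy-4,4-dimethylcyclohexa-2,5-dien-1-one (target), via Mannich base 10 (not isolated), via enone methide 11 (not isolated)
Conditions: 4, CH2=NMe2+ I− (1.0 equiv), NaOAc (1.2 equiv), MeCN, 0 °C → rt, 1 h; then 9 (1.5 equiv), 70 °C, N2 sweep, 6 h; 1 M HCl wash
Reagents that add atoms: Eschenmoser's salt (N,N-dimethylmethyleneiminium iodide), C=[N+](C)C.[I-]
Why: A Mannich reaction at the only free ring carbon of 4 consumes all of 4 before 9 is added (so no homodimer can form), thermal loss of Me2NH gives the enone methide 11, and the phenolate of 9 adds through C3 in a Friedel–Crafts-type Michael addition (as in alkylidene-syncarpic acid/acylphloroglucinol couplings), where C3 and C5 of 9 are equivalent so one regioisomer results and excess 9 limits double alkylation; no stereocentre is formed.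

**Compound list**
1 | acetylacetone (pentane-2,4-dione) | CC(=O)CC(C)=O | starting material
2 | dimethyl 2,2-dimethylmalonate | COC(=O)C(C)(C)C(=O)OC | starting material
3 | methyl 2,2-dimethyl-3,5,7-trioxooctanoate (not isolated) | COC(=O)C(C)(C)C(=O)CC(=O)CC(C)=O | intermediate
4 | acetylfilicinic acid, 2-acetyl-3,5-dihydroxy-4,4-dimethylcyclohexa-2,5-dien-1-one | CC(=O)C1=C(O)C(C)(C)C(O)=CC1=O | intermediate
5 | 4-methoxy-6-methyl-2H-pyran-2-one | COC1=CC(=O)OC(C)=C1 | starting material
6 | N-methoxy-N-methylbutanamide | CCCC(=O)N(C)OC | starting material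
7 | 4-methoxy-6-(2-oxopentyl)-2H-pyran-2-one (not isolated) | CCCC(=O)CC1=CC(OC)=CC(=O)O1 | intermediate
8 | methyl (2E)-3-methoxy-5,7-dioxodec-2-enoate (not isolated) | COC(=O)/C=C(/OC)CC(=O)CC(=O)CCC | intermediate
9 | 1-(2,6-dihydroxy-4-methoxyphenyl)butan-1-one | CCCC(=O)c1c(O)cc(OC)cc1O | intermediate
10 | 2-acetyl-6-[(dimethylamino)methyl]-3,5-dihydroxy-4,4-dimethylcyclohexa-2,5-dien-1-one (Mannich base, not isolated) | CN(C)CC1=C(O)C(C)(C)C(O)=C(C(C)=O)C1=O | intermediate
11 | 2-acetyl-3-hydroxy-4,4-dimethyl-6-methylidenecyclohex-2-ene-1,5-dione (enone methide, not isolated) | C=C1C(=O)C(C)(C)C(O)=C(C(C)=O)C1=O | intermediate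
12 | 2-acetyl-6-[(3-butanoyl-2,4-dihydroxy-6-methoxyphenyl)methyl]-3,5-dihydroxy-4,4-dimethylcyclohexa-2,5-dien-1-one | CCCC(=O)c1c(O)cc(OC)c(CC2=C(O)C(C)(C)C(O)=C(C(C)=O)C2=O)c1O | target

**Total step count:** 3. **Longest linear sequence:** 2 (step 1 or step 2, then step 3).

**Steps most likely to fail, most risky first**

Step 1. The neopentyl-type ester may react slowly. Intermediate 3 may stall as the O-acylated enol lactone, or lose methyl isobutyrate by retro-Claisen cleavage. The fallback sets out from 2 and comes back at 4. It closes the ring at the triketide stage through a more reactive primary carbanion and introduces the acetyl group afterwards. Diester 2 is condensed with the lithium enolate of acetone (2 equiv, THF, −78 °C → rt) to give methyl 2,2-dimethyl-3,5-dioxohexanoate F1. The dianion of F1 (LDA, 2.2 equiv, THF, 0 °C → reflux) undergoes Dieckmann closure to filicinic acid F2. C-acetylation of F2 (Ac2O, BF3·OEt2, 60 °C) then gives 4.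

Step 2. The pyranone anion may be acylated incompletely. The anionic keto-pyranone 7 may resist methoxide opening. Ester 8 may divert to a γ-pyranone or to the aldol-type resorcylate. The fallback sets out from 6 and comes back at 9. It uses a ready-made arene and employs 6 to acylate an aryllithium. Purchased 5-methoxyresorcinol F3 is protected (MOMCl, iPr2NEt, CH2Cl2) to give 1-methoxy-3,5-bis(methoxymethoxy)benzene F4. Directed ortho-lithiation between the two OMOM groups (n-BuLi, THF, 0 °C) followed by addition of 6 gives 1-[4-methoxy-2,6-bis(methoxymethoxy)phenyl]butan-1-one F5. HCl in MeOH (50 °C) removes both MOM groups to give 9.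

Step 3. Methide 11 may dimerise. Retro-Mannich or retro-Michael exchange may scramble the partners into homodimers. Product 12 may be alkylated a second time. The fallback sets out from 9 and comes back at 12. It first fixes the bridge carbon to the arene at the aldehyde oxidation level, so scrambling is impossible. Rieche formylation of 9 (Cl2CHOMe, TiCl4, CH2Cl2, −10 °C, aqueous work-up) gives 3-butanoyl-2,4-dihydroxy-6-methoxybenzaldehyde F6. Organocatalytic reductive Knoevenagel alkylation with 4 (L-proline cat., Hantzsch ester, CH2Cl2/EtOH, rt) passes through 2-acetyl-6-[(3-butanoyl-2,4-dihydroxy-6-methoxyphenyl)methylidene]-3-hydroxy-4,4-dimethylcyclohex-2-ene-1,5-dione F7. Hydride transfer reduces F7 in situ to 12.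

**Further compounds**
F1 | step 1 | methyl 2,2-dimethyl-3,5-dioxohexanoate | COC(=O)C(C)(C)C(=O)CC(C)=O
F2 | step 1 | filicinic acid (3,5-dihydroxy-4,4-dimethylcyclohexa-2,5-dien-1-one) | CC1(C)C(O)=CC(=O)C=C1O
F3 | step 2 | 5-methoxyresorcinol (purchased) | COc1cc(O)cc(O)c1
F4 | step 2 | 1-methoxy-3,5-bis(methoxymethoxy)benzene | COCOc1cc(OC)cc(OCOC)c1
F5 | step 2 | 1-[4-methoxy-2,6-bis(methoxymethoxy)phenyl]butan-1-one | CCCC(=O)c1c(OCOC)cc(OC)cc1OCOC
F6 | step 3 | 3-butanoyl-2,4-dihydroxy-6-methoxybenzaldehyde | CCCC(=O)c1c(O)cc(OC)c(C=O)c1O
F7 | step 3 | 2-acetyl-6-[(3-butanoyl-2,4-dihydroxy-6-methoxyphenyl)methylidene]-3-hydroxy-4,4-dimethylcyclohex-2-ene-1,5-dione (transient, E/Z not defined) | CCCC(=O)c1c(O)cc(OC)c(C=C2C(=O)C(C)(C)C(O)=C(C(C)=O)C2=O)c1O
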